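**Retrosynthetic overview**
1. Target ⇐ Z-selective semireduction of C4≡C5 and desilylation of a 19-membered enyne ansa-lactam.
2. That lactam ⇐ reductive O→N acyl-shift ring expansion of an 18-membered o-nitroaryl ansa-lactone (C1 moves from O21 to N; ring grows from 18 to 19 atoms).
3. The 18-membered lactone ⇐ intramolecular Sonogashira coupling (C3–C4) of an aryl (E)-3-iodo-2-methylacrylate that carries the terminal alkyne; the ester comes from the nitrophenol and the iodoacrylic acid.
4. Acyclic chain ⇐ stepwise growth from the aryl aldehyde: Z-crotylboration (C14–C15), hydroformylation (C11), enamine α-oxyamination (C12–O), Z-crotylboration (C10–C11), cross-metathesis with methacrolein (C8=C9), syn-propargylation (C6–C7).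
5. Arene ⇐ hydroquinone (silylation, ortho-formylation, nitration). Ring order: benzene ring (bought) → 18-membered lactone → 19-membered lactam.

Assumption and notation: ansamycin numbering is used (C1 amide carbonyl, C2–C15 ansa chain, C16–C21 arene; C18 and C21 carry O, C20 carries N); the target is the free hydroquinone, so steps 19–21 run under argon. Ar = 2-[(4-methoxybenzyl)oxy]-3-nitro-5-[(triisopropylsilyl)oxy]phenyl; TIPS = triisopropylsilyl; PMB = 4-methoxybenzyl; TEMP-O = (2,2,6,6-tetramethylpiperidin-1-yl)oxy; Bpin = pinacolatoboryl; (R)-TRIP = (R)-3,3'-bis(2,4,6-triisopropylphenyl)-1,1'-binaphthyl-2,2'-diyl hydrogen phosphate.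

**Route**

Step 1
Reactants: 1 hydroquinone (benzene-1,4-diol)
Product: 2 4-[(triisopropylsilyl)oxy]phenol
Conditions: iPr3SiCl (1 equiv), imidazole, DMF, 0 °C → rt (1 in threefold excess)
Reagents that add atoms: triisopropylsilyl chloride, CC(C)[Si](Cl)(C(C)C)C(C)C
Why: Statistical mono-silylation of the symmetrical diol (silyl ether formation) with the diol in excess; the bulky TIPS ether is chosen to last until step 20.

Step 2
Reactants: 2 4-[(triisopropylsilyl)oxy]phenol
Product: 3 2-hydroxy-5-[(triisopropylsilyl)oxy]benzaldehyde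
Conditions: MgCl2, Et3N, (CH2O)n, MeCN, reflux
Reagents that add atoms: formaldehyde (as paraformaldehyde), C=O
Why: Magnesium-phenoxide-directed ortho-formylation (Casnati–Skattebøl reaction) puts the future C15 only ortho to the free OH, a second formaldehyde oxidising the benzylic alkoxide by hydride transfer.

Step 3
Reactants: 3 2-hydroxy-5-[(triisopropylsilyl)oxy]benzaldehyde
Product: 4 2-hydroxy-3-nitro-5-[(triisopropylsilyl)oxy]benzaldehyde
Conditions: HNO3 (70 %, 1.1 equiv), AcOH, 15 °C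
Reagents that add atoms: nitric acid, O[N+](=O)[O-]
Why: Electrophilic aromatic nitration is steered by the free phenol to its only open ortho position (C20), as in the nitration of the 5-methoxy analogue.

Step 4
Reactants: 4 2-hydroxy-3-nitro-5-[(triisopropylsilyl)oxy]benzaldehyde
Product: 5 2-[(4-methoxybenzyl)oxy]-3-nitro-5-[(triisopropylsilyl)oxy]benzaldehyde (Ar–CHO)
Conditions: PMBCl, K2CO3, Bu4NI (cat.), DMF, rt
Reagents that add atoms: 4-methoxybenzyl chloride, COc1ccc(CCl)cc1
Why: Williamson etherification of the acidic nitrophenol masks O21 with a group that has no alkene (needed for steps 7 and 11) and is later removed oxidatively without touching the silyl ether.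

Step 5
Reactants: 5 Ar–CHO
Product: 7 (1R,2S)-1-Ar-2-methylbut-3-en-1-ol (C15 R; C14 S), via pinacol borate ester 6 (not isolated)
Conditions: (Z)-crotyl-Bpin (1.5 equiv), (R)-TRIP (5 mol %), 4 Å MS, toluene, −30 °C; aq. NaHCO3 work-up
Reagents that add atoms: (Z)-crotylboronic acid pinacol ester, C/C=C\CB1OC(C)(C)C(C)(C)O1
Why: Chiral-phosphoric-acid-catalysed crotylboration through a chair Zimmerman–Traxler transition state, where the Z-crotyl geometry gives the syn C14-Me/C15-OH pair and (R)-TRIP directs attack to the Re face of the aldehyde (C15 R, C14 S).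

Step 6
Reactants: 7 (1R,2S)-1-Ar-2-methylbut-3-en-1-ol
Product: 8 (1R,2S)-1-Ar-1-methoxy-2-methylbut-3-ene (C15 methyl ether)
Conditions: Me3OBF4, Proton-sponge, 4 Å MS, CH2Cl2, rt
Reagents that add atoms: trimethyloxonium tetrafluoroborate, C[O+](C)C.F[B-](F)(F)F
Why: O-Methylation with Meerwein salt buffered by Proton-sponge alkylates the hindered benzylic alcohol without alkoxide formation, so the aryl silyl ether and nitroarene are not endangered.

Step 7
Reactants: 8 (1R,2S)-1-Ar-1-methoxy-2-methylbut-3-ene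
Product: 9 (4S,5R)-5-Ar-5-methoxy-4-methylpentanal (aldehyde carbon = C11)
Conditions: Rh(acac)(CO)2 (1 mol %), BIPHEPHOS (3 mol %), CO/H2 (1:1, 10 bar), toluene, 60 °C
Reagents that add atoms: carbon monoxide, [C-]#[O+]
Why: Rhodium/bisphosphite-catalysed linear-selective hydroformylation adds C11 at the terminal alkene carbon, the allylic branch at C14 reinforcing anti-Markovnikov selectivity.

Step 8
Reactants: 9 (4S,5R)-5-Ar-5-methoxy-4-methylpentanal
Product: 10 (2S,4S,5R)-5-Ar-5-methoxy-4-methyl-2-(TEMP-O)pentanal (C12 S)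
Conditions: TEMPO (1.2 equiv), (5S)-5-benzyl-2,2,3-trimethylimidazolidin-4-one·CF3CO2H (20 mol %), CuCl2·2H2O (10 mol %), air, DMF, −10 °C
Reagents that add atoms: TEMPO, CC1(C)CCCC(C)(C)N1[O]
Why: Enamine-catalysed α-oxyamination in which the benzyl arm of the (5S)-imidazolidinone shields one face of the E-enamine so the copper-bound TEMPO adds to the other, setting C12 (S) and installing an O-protecting group that the zinc of step 19 removes.

Step 9
Reactants: 10 (2S,4S,5R)-5-Ar-5-methoxy-4-methyl-2-(TEMP-O)pentanal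
Product: 12 (3S,4R,5S,7S,8R)-8-Ar-8-methoxy-3,7-dimethyl-5-(TEMP-O)oct-1-en-4-ol (C10 S; C11 R), via pinacol borate ester 11 (not isolated)
Conditions: (Z)-crotyl-Bpin (2 equiv), (R)-TRIP (10 mol %), 4 Å MS, toluene, −30 → 0 °C; aq. NaHCO3 work-up
Reagents that add atoms: (Z)-crotylboronic acid pinacol ester, C/C=C\CB1OC(C)(C)C(C)(C)O1
Why: Second Z-crotylboration (chair transition state) gives syn C10-Me/C11-OH, and the Re-face preference of (R)-TRIP is matched with the Cornforth/Felkin preference of the α-aminoxy aldehyde for the 11,12-anti product.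

Step 10
Reactants: 12 (3S,4R,5S,7S,8R)-8-Ar-8-methoxy-3,7-dimethyl-5-(TEMP-O)oct-1-en-4-ol
Product: 13 C11-O-methyl ether of 12 (C10 S; C11 R; C12 S; C14 S; C15 R)
Conditions: Me3OBF4, Proton-sponge, 4 Å MS, CH2Cl2, rt
Reagents that add atoms: trimethyloxonium tetrafluoroborate, C[O+](C)C.F[B-](F)(F)F
Why: Base-free Meerwein methylation of the only free hydroxyl; the hindered alkoxyamine nitrogen is not alkylated.

Step 11
Reactants: 13 C11-O-methyl ether of 12; 14 methacrolein
Product: 15 (2E,4S,5R,6S,8S,9R)-9-Ar-5,9-dimethoxy-2,4,8-trimethyl-6-(TEMP-O)non-2-enal (C7 aldehyde; C8=C9 E)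
Conditions: 14 (10 equiv), RuCl2(=CH-C6H4-2-OiPr)(H2IMes) (Hoveyda–Grubbs second-generation catalyst, 10 mol %), CH2Cl2, 40 °C
Reagents that add atoms: none
Why: Olefin cross-metathesis of the monosubstituted alkene with excess methacrolein gives the thermodynamically favoured (E)-trisubstituted enal, the 1,1-disubstituted partner suppressing homodimerisation.

Step 12
Reactants: 16 but-3-yn-2-ol (the appropriate enantiomer for step 14)
Product: 17 but-3-yn-2-yl methanesulfonate
Conditions: MsCl, Et3N, CH2Cl2, −78 °C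
Reagents that add atoms: methanesulfonyl chloride, CS(=O)(=O)Cl
Why: Sulfonylation at oxygen leaves the stereocentre untouched and provides the leaving group for the stereospecific displacement.

Step 13
Reactants: 17 but-3-yn-2-yl methanesulfonate
Product: 18 tributyl(buta-1,2-dien-1-yl)stannane
Conditions: Bu3SnH, LiN(iPr)2, THF, 0 °C; CuBr·SMe2, −78 °C; then 17
Reagents that add atoms: tributyltin hydride, CCCC[SnH](CCCC)CCCC
Why: Anti SN2' displacement of the propargylic mesylate by the stannylcuprate (Marshall allenylstannane synthesis) transfers central to axial chirality and gives one enantiomer of the allene.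

Step 14
Reactants: 15 (2E,4S,5R,6S,8S,9R)-enal; 18 allenylstannane (the enantiomer that gives C6 S, C7 R)
Product: 19 (3S,4R,5E,7S,8R,9S,11S,12R)-12-Ar-8,12-dimethoxy-3,5,7,11-tetramethyl-9-(TEMP-O)dodec-5-en-1-yn-4-ol (C6 S; C7 R)
Conditions: BF3·OEt2 (2 equiv), CH2Cl2, −78 °C
Reagents that add atoms: none
Why: BF3-promoted anti SE2' addition of the chiral allenylstannane through an open transition state (Marshall propargylation) gives the syn homopropargylic alcohol under reagent control, the new C–C bond forming at C6, the carbon that bore the mesylate.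

Step 15
Reactants: 19 homopropargylic alcohol
Product: 21 C7 primary carbamate of 19, via N-trichloroacetyl carbamate 20 (not isolated)
Conditions: Cl3CC(O)NCO, CH2Cl2, 0 °C; then K2CO3 (cat.), MeOH, 0 °C
Reagents that add atoms: trichloroacetyl isocyanate, O=C=NC(=O)C(Cl)(Cl)Cl
Why: Addition of the hindered allylic alcohol to the highly electrophilic isocyanate and mild methanolysis of the trichloroacetyl group (Kočovský carbamate synthesis) install the carbamate with retention at C7.

Step 16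
Reactants: 21 C7 carbamate (O21-PMB ether)
Product: 22 free C21 nitrophenol (PMB removed; C18–OTIPS; C12–O-TEMP; C7 carbamate; terminal alkyne)
Conditions: DDQ, CH2Cl2/pH 7 phosphate buffer (10:1), 0 °C → rt
Reagents that add atoms: none
Why: Oxidative cleavage of the 4-methoxybenzyl ether by DDQ (hydride abstraction, then hydrolysis) frees the nitrophenol while silyl ether, alkoxyamine, carbamate and alkyne are inert.

Step 17
Reactants: 22 C21 nitrophenol; 23 (E)-3-iodo-2-methylprop-2-enoic acid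
Product: 24 O21-aryl (E)-3-iodo-2-methylacrylate (C1–C3 attached to O21)
Conditions: EDC·HCl, DMAP, CH2Cl2, 0 °C → rt
Reagents that add atoms: none
Why: Steglich-type carbodiimide/DMAP esterification acylates the only free hydroxyl, the acidic nitrophenol, giving an activated aryl ester that stores C1 on O21.

Step 18
Reactants: 24 O21-aryl (E)-3-iodo-2-methylacrylate
Product: 25 18-membered o-nitroaryl enyne ansa-lactone (ring through O21, C21, C16, C15…C1; C2=C3 E; C4≡C5)
Conditions: Pd(PPh3)4 (15 mol %), CuI (30 mol %), Et3N, degassed THF (1 mM, syringe-pump addition), rt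
Reagents that add atoms: none
Why: Intramolecular Sonogashira coupling of the reactive β-iodoacrylate with the terminal alkyne under high dilution forges C3–C4 with retention of the E geometry, and the tertiary amine base does not cleave the aryl ester.

Step 19
Reactants: 25 18-membered o-nitroaryl enyne ansa-lactone
Product: 28 19-membered enyne ansa-lactam (C1–N amide; C21–OH and C12–OH free; C18–OTIPS), via aminoaryl macrolactone 26 (not isolated), via alkoxyamine macrolactam 27 (not isolated)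
Conditions: Zn dust, AcOH/THF/H2O (3:1:1), rt then 50 °C, argon
Reagents that add atoms: none
Why: Proposed new method: zinc reduction turns the ortho-nitro group of the 18-membered aryl ansa-lactone into an aniline held next to the ester oxygen, which attacks the activated aryl ester transannularly through a five-membered 2-hydroxy-2,3-dihydrobenzoxazole tetrahedral intermediate whose collapse expels the phenoxide and inserts N into the macrocycle (18 → 19 ring atoms, driven by amide over aryl ester stability), after which the same reagent on warming cleaves the alkoxyamine N–O bond to free C12–OH; the closest known reaction type is the O→N acyl migration of 2-aminophenyl esters and nitro-reduction-triggered acyl-transfer ring expansion of small lactones, not yet shown for closing an ansamycin macrolactam.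

Step 20
Reactants: 28 19-membered enyne ansa-lactam (C18–OTIPS)
Product: 29 4,5-didehydro hydroquinone lactam (C18–OH free; C4≡C5)
Conditions: Bu4NF, AcOH, THF, 0 °C, argon
Reagents that add atoms: none
Why: Fluoride-mediated desilylation of the aryl silyl ether, buffered with acetic acid so the hydroquinone is not exposed as its air-sensitive dianion.

Step 21
Reactants: 29 4,5-didehydro hydroquinone lactam
Product: 30 target macrolactam CNP0548031.1
Conditions: Zn dust activated with Cu(OAc)2 and AgNO3, MeOH/H2O (1:1), 35 °C, argon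
Reagents that add atoms: none
Why: Boland reduction, in which activated zinc reduces only the conjugated alkyne by syn delivery of hydrogen to give the (4Z) alkene of the (2E,4Z)-dienamide without over-reduction and under conditions that keep the hydroquinone reduced.

**Compound list**
1 | hydroquinone | Oc1ccc(O)cc1 | starting material
2 | 4-[(triisopropylsilyl)oxy]phenol | Oc1ccc(O[Si](C(C)C)(C(C)C)C(C)C)cc1 | intermediate
3 | 2-hydroxy-5-[(triisopropylsilyl)oxy]benzaldehyde | O=Cc1cc(O[Si](C(C)C)(C(C)C)C(C)C)ccc1O | intermediate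
4 | 2-hydroxy-3-nitro-5-[(triisopropylsilyl)oxy]benzaldehyde | O=[N+]([O-])c1cc(O[Si](C(C)C)(C(C)C)C(C)C)cc(c1O)C=O | intermediate
5 | 2-[(4-methoxybenzyl)oxy]-3-nitro-5-[(triisopropylsilyl)oxy]benzaldehyde (Ar–CHO) | O=[N+]([O-])c1cc(O[Si](C(C)C)(C(C)C)C(C)C)cc(c1OCc2ccc(OC)cc2)C=O | intermediate
6 | pinacol borate ester of 7 (not isolated) | O=[N+]([O-])c1cc(O[Si](C(C)C)(C(C)C)C(C)C)cc(c1OCc2ccc(OC)cc2)[C@H](OB3OC(C)(C)C(C)(C)O3)[C@@H](C)C=C | intermediate
7 | (1R,2S)-1-Ar-2-methylbut-3-en-1-ol | O=[N+]([O-])c1cc(O[Si](C(C)C)(C(C)C)C(C)C)cc(c1OCc2ccc(OC)cc2)[C@H](O)[C@@H](C)C=C | intermediate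
8 | (1R,2S)-1-Ar-1-methoxy-2-methylbut-3-ene | O=[N+]([O-])c1cc(O[Si](C(C)C)(C(C)C)C(C)C)cc(c1OCc2ccc(OC)cc2)[C@H](OC)[C@@H](C)C=C | intermediate
9 | (4S,5R)-5-Ar-5-methoxy-4-methylpentanal | O=[N+]([O-])c1cc(O[Si](C(C)C)(C(C)C)C(C)C)cc(c1OCc2ccc(OC)cc2)[C@H](OC)[C@@H](C)CCC=O | intermediate
10 | (2S,4S,5R)-5-Ar-5-methoxy-4-methyl-2-(TEMP-O)pentanal | O=[N+]([O-])c1cc(O[Si](C(C)C)(C(C)C)C(C)C)cc(c1OCc2ccc(OC)cc2)[C@H](OC)[C@@H](C)C[C@H](ON3C(C)(C)CCCC3(C)C)C=O | intermediate
11 | pinacol borate ester of 12 (not isolated) | O=[N+]([O-])c1cc(O[Si](C(C)C)(C(C)C)C(C)C)cc(c1OCc2ccc(OC)cc2)[C@H](OC)[C@@H](C)C[C@H](ON3C(C)(C)CCCC3(C)C)[C@H](OB4OC(C)(C)C(C)(C)O4)[C@@H](C)C=C | intermediate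
12 | (3S,4R,5S,7S,8R)-8-Ar-8-methoxy-3,7-dimethyl-5-(TEMP-O)oct-1-en-4-ol | O=[N+]([O-])c1cc(O[Si](C(C)C)(C(C)C)C(C)C)cc(c1OCc2ccc(OC)cc2)[C@H](OC)[C@@H](C)C[C@H](ON3C(C)(C)CCCC3(C)C)[C@H](O)[C@@H](C)C=C | intermediate
13 | C11-O-methyl ether of 12 | O=[N+]([O-])c1cc(O[Si](C(C)C)(C(C)C)C(C)C)cc(c1OCc2ccc(OC)cc2)[C@H](OC)[C@@H](C)C[C@H](ON3C(C)(C)CCCC3(C)C)[C@H](OC)[C@@H](C)C=C | intermediate
14 | methacrolein | C=C(C)C=O | starting material
15 | (2E,4S,5R,6S,8S,9R)-9-Ar-5,9-dimethoxy-2,4,8-trimethyl-6-(TEMP-O)non-2-enal | O=[N+]([O-])c1cc(O[Si](C(C)C)(C(C)C)C(C)C)cc(c1OCc2ccc(OC)cc2)[C@H](OC)[C@@H](C)C[C@H](ON3C(C)(C)CCCC3(C)C)[C@H](OC)[C@@H](C)/C=C(\C)C=O | intermediate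
16 | but-3-yn-2-ol (one enantiomer; the SMILES omit the configuration of 16–18) | C#CC(C)O | starting material
17 | but-3-yn-2-yl methanesulfonate | C#CC(C)OS(C)(=O)=O | intermediate
18 | tributyl(buta-1,2-dien-1-yl)stannane | CCCC[Sn](CCCC)(CCCC)C([H])=C=C([H])C | intermediate
19 | (3S,4R,5E,7S,8R,9S,11S,12R)-12-Ar-8,12-dimethoxy-3,5,7,11-tetramethyl-9-(TEMP-O)dodec-5-en-1-yn-4-ol | O=[N+]([O-])c1cc(O[Si](C(C)C)(C(C)C)C(C)C)cc(c1OCc2ccc(OC)cc2)[C@H](OC)[C@@H](C)C[C@H](ON3C(C)(C)CCCC3(C)C)[C@H](OC)[C@@H](C)/C=C(\C)[C@H](O)[C@@H](C)C#C | intermediate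
20 | N-trichloroacetyl carbamate of 19 (not isolated) | O=[N+]([O-])c1cc(O[Si](C(C)C)(C(C)C)C(C)C)cc(c1OCc2ccc(OC)cc2)[C@H](OC)[C@@H](C)C[C@H](ON3C(C)(C)CCCC3(C)C)[C@H](OC)[C@@H](C)/C=C(\C)[C@H](OC(=O)NC(=O)C(Cl)(Cl)Cl)[C@@H](C)C#C | intermediate
21 | C7 primary carbamate of 19 | O=[N+]([O-])c1cc(O[Si](C(C)C)(C(C)C)C(C)C)cc(c1OCc2ccc(OC)cc2)[C@H](OC)[C@@H](C)C[C@H](ON3C(C)(C)CCCC3(C)C)[C@H](OC)[C@@H](C)/C=C(\C)[C@H](OC(N)=O)[C@@H](C)C#C | intermediate
22 | C21 nitrophenol (PMB removed from 21) | O=[N+]([O-])c1cc(O[Si](C(C)C)(C(C)C)C(C)C)cc(c1O)[C@H](OC)[C@@H](C)C[C@H](ON3C(C)(C)CCCC3(C)C)[C@H](OC)[C@@H](C)/C=C(\C)[C@H](OC(N)=O)[C@@H](C)C#C | intermediate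
23 | (E)-3-iodo-2-methylprop-2-enoic acid | C/C(=C\I)C(O)=O | starting material
24 | O21-aryl (E)-3-iodo-2-methylacrylate of 22 | O=[N+]([O-])c1cc(O[Si](C(C)C)(C(C)C)C(C)C)cc(c1OC(=O)/C(C)=C/I)[C@H](OC)[C@@H](C)C[C@H](ON3C(C)(C)CCCC3(C)C)[C@H](OC)[C@@H](C)/C=C(\C)[C@H](OC(N)=O)[C@@H](C)C#C | intermediate
25 | 18-membered o-nitroaryl enyne ansa-lactone | O=[N+]([O-])c1cc(O[Si](C(C)C)(C(C)C)C(C)C)cc(c1O2)[C@H](OC)[C@@H](C)C[C@H](ON3C(C)(C)CCCC3(C)C)[C@H](OC)[C@@H](C)/C=C(\C)[C@H](OC(N)=O)[C@@H](C)C#C/C=C(\C)C2=O | intermediate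
26 | o-aminoaryl 18-membered ansa-lactone (not isolated) | Nc1cc(O[Si](C(C)C)(C(C)C)C(C)C)cc(c1O2)[C@H](OC)[C@@H](C)C[C@H](ON3C(C)(C)CCCC3(C)C)[C@H](OC)[C@@H](C)/C=C(\C)[C@H](OC(N)=O)[C@@H](C)C#C/C=C(\C)C2=O | intermediate
27 | 19-membered enyne ansa-lactam with C12–O-TEMP (not isolated) | N2c1cc(O[Si](C(C)C)(C(C)C)C(C)C)cc(c1O)[C@H](OC)[C@@H](C)C[C@H](ON3C(C)(C)CCCC3(C)C)[C@H](OC)[C@@H](C)/C=C(\C)[C@H](OC(N)=O)[C@@H](C)C#C/C=C(\C)C2=O | intermediate
28 | 19-membered enyne ansa-lactam (C12–OH, C21–OH, C18–OTIPS) | N2c1cc(O[Si](C(C)C)(C(C)C)C(C)C)cc(c1O)[C@H](OC)[C@@H](C)C[C@H](O)[C@H](OC)[C@@H](C)/C=C(\C)[C@H](OC(N)=O)[C@@H](C)C#C/C=C(\C)C2=O | intermediate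
29 | 4,5-didehydro hydroquinone lactam | N2c1cc(O)cc(c1O)[C@H](OC)[C@@H](C)C[C@H](O)[C@H](OC)[C@@H](C)/C=C(\C)[C@H](OC(N)=O)[C@@H](C)C#C/C=C(\C)C2=O | intermediate
30 | CNP0548031.1 (2E,4Z,8E; 6S,7R,10S,11R,12S,14S,15R) | CO[C@@H]1[C@@H](C)/C=C(\C)[C@H](OC(N)=O)[C@@H](C)/C=C\C=C(/C)C(=O)Nc2cc(O)cc(c2O)[C@H](OC)[C@@H](C)C[C@@H]1O | target

**Step count and risk**
Total steps: 21. Longest linear sequence: 19 (steps 1–11, then 14–21); steps 12–13 form the side branch.

Most likely to fail:

Step 19 (the proposed ring expansion). The transannular acyl shift may be slowed by the macrocycle, or the aryl lactone may open before the amine is formed. The fallback sets out from 24 and comes back at 27, and uses only known chemistry. 24 is reduced with Fe powder and NH4Cl (EtOH/H2O, 60 °C). The acyclic 2-aminophenyl ester then rearranges by the classical O→N acyl migration to the acyclic N-(2-hydroxyaryl) (E)-3-iodo-2-methylacrylamide F1. An intramolecular Sonogashira coupling (Pd(PPh3)4, CuI, Et3N, THF, 1 mM) closes the 19-membered ring directly at C3–C4 to give 27. From 27 only the zinc/acetic acid N–O cleavage of step 19 is needed to reach 28. The amide is thus made before the ring, and no ring-size change is required.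

Step 18 (macrocyclic Sonogashira). Oligomerisation, alkyne homocoupling or strain in the 18-membered enyne ring may defeat it. The fallback sets out from 22 and comes back at 25. 22 and 23 are joined intermolecularly by Sonogashira coupling (Pd(PPh3)4, CuI, Et3N, THF, rt) to give the seco enynoic acid F2. F2 is closed at the C1–O21 bond by Shiina macrolactonisation (2-methyl-6-nitrobenzoic anhydride, DMAP, Et3N, CH2Cl2, high dilution) to give 25. The ring is closed by C–O instead of C–C bond formation, and the enynoic acid has no Z-alkene that could isomerise on activation.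

Step 11 (cross-metathesis). The alkene is α-branched and sits next to a bulky alkoxyamine, so conversion may stall. The fallback sets out from 13 and comes back at 15. Oxidative cleavage of the terminal alkene (OsO4 cat., NaIO4, 2,6-lutidine, dioxane/H2O) gives the C9 aldehyde F3. F3 is used without delay in a Wittig olefination with Ph3P=C(CH3)CHO (toluene, 80 °C), which gives the (E)-enal 15.

Further compounds
F1 | step 19 | acyclic N-(2-hydroxyaryl) (E)-3-iodo-2-methylacrylamide (C18–OTIPS; C12–O-TEMP; C7 carbamate; terminal alkyne) | I/C=C(\C)C(=O)Nc1cc(O[Si](C(C)C)(C(C)C)C(C)C)cc(c1O)[C@H](OC)[C@@H](C)C[C@H](ON2C(C)(C)CCCC2(C)C)[C@H](OC)[C@@H](C)/C=C(\C)[C@H](OC(N)=O)[C@@H](C)C#C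
F2 | step 18 | seco (2E)-2-methyl-en-4-ynoic acid with free C21 nitrophenol | O=[N+]([O-])c1cc(O[Si](C(C)C)(C(C)C)C(C)C)cc(c1O)[C@H](OC)[C@@H](C)C[C@H](ON2C(C)(C)CCCC2(C)C)[C@H](OC)[C@@H](C)/C=C(\C)[C@H](OC(N)=O)[C@@H](C)C#C/C=C(\C)C(O)=O
F3 | step 11 | C9 aldehyde from cleavage of 13 | O=[N+]([O-])c1cc(O[Si](C(C)C)(C(C)C)C(C)C)cc(c1OCc2ccc(OC)cc2)[C@H](OC)[C@@H](C)C[C@H](ON3C(C)(C)CCCC3(C)C)[C@H](OC)[C@@H](C)C=O
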